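## Structural features

The target is methyl 7-hydroxy-5-[2-(4-hydroxyphenyl)ethyl]-2,2-dimethyl-8-(3-methylbut-2-enyl)-2H-chromene-6-carboxylate. Its core is a hexasubstituted benzene (ring A) numbered here C1 (CO2Me), C2 (OH), C3 (prenyl), C4 (pyran oxygen O1′), C5 (pyran carbon C4′) and C6 (arylethyl), fused along C4–C5 to a 2,2-dimethyl-2H-pyran. A saturated two-carbon tether joins C6 to a para-hydroxyphenyl ring, and the molecule has no stereocentre, so every selectivity question is one of regiochemistry on ring A. The fragile groups are the prenyl alkene between two phenolic oxygens (acid closes it to a chroman; halogens and electrophilic oxidants attack it), the styrene-like C3′=C4′ bond of the pyran, the chelated salicylate ester and the free phenols. The real difficulty is ring A: six different substituents in a fixed order leave only C5 open for late substitution, and stepwise substitution of a resorcinol runs into the C3/C5 ambiguity. Read from C2 to C6, ring A has the pattern of a triketide lactone, with oxygen on C2 and C4 and carbon branches on C3 and C6. It is a 4-oxy-3-prenyl-6-(arylethyl)-2-pyranone whose ring oxygen sits where C1 belongs. The key step exchanges that oxygen for the ester-bearing C1, forming C1–C2 by enolate addition to the lactone carbonyl and C1–C6 by aldol closure. Five ring carbons and three substituents therefore arrive in the right order from a lactone built by two enolate alkylations, and the pyran ring is closed last at the only free position.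

## Logic of the disconnections

19 ⇒ 18. Only the O–Si bond of the remote phenol is cut. Keeping this phenol capped until the end leaves a single nucleophilic phenol for the pyran annulation. The forward step must remove silicon without touching the salicylate ester or the chromene, which buffered fluoride does.

18 ⇒ 15 + 16. The pyran ring is cut at C5–C4′ and O4–C2′, which removes one ring and gives a resorcylate and a five-carbon enal. The cut is placed here because C5 is the only unsubstituted position of ring A and lies ortho to the C4 hydroxyl and para to the C2 hydroxyl. The forward step needs C–C bond formation at a position flanked by the arylethyl chain on a ring deactivated by the ester.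

15 ⇒ 14. The O4–CH2 acetal bond is cut, because O4 must be an ether during the ring edit and a free hydroxyl for the annulation. The forward step needs acid mild enough to spare the prenyl group between two oxygens.

14 ⇒ 9 + 10. C1–C2 and C1–C6 are cut, excising C1 with its ester and leaving a lactone in which an oxygen bridges C2 and C6. This is the largest simplification of the plan: a hexasubstituted benzene becomes a trisubstituted 2-pyranone plus a two-carbon ester. The forward step needs the enolate of 10 to attack the lactone carbonyl of 9, not C6, C4 or the acidic side-chain CH2, and needs the opened chain to reclose through carbon.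

9 ⇒ 8. The O4–CH2 bond is cut. The acidic hydroxyl of 8 would be deprotonated by the enolate and the resulting anion would deactivate the lactone carbonyl, so it is masked. The forward step needs O-alkylation at O4 rather than at the lactone oxygen or C3.

8 ⇒ 6 + 7. The C3–CH2 bond to the prenyl group is cut, since C3 is the nucleophilic carbon of the vinylogous acid. The forward step needs carbon rather than oxygen allylation and attack at the primary end of the allyl unit.

6 ⇒ 4 + 3. The CH2–CH2 bond of the arylethyl chain is cut, leading to a commodity lactone and a benzylic bromide. The forward step needs the dianion of 4 to react at its methyl-derived carbon and not at oxygen.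

3 ⇒ 2 ⇒ 1. The C–Br bond and then the O–Si bond are cut, leading to a commercial hydroxybenzyl alcohol. The forward steps need silylation of the phenol in preference to the primary alcohol and a neutral bromination.

## Other disconnections considered

Alternative 1: The cut runs through C1–C6 and C2–C3 of ring A and leads to the open-chain enone A1 and dimethyl malonate A2.
- Forward step: alkoxide-mediated conjugate addition of A2 to the β-carbon of A1, then Claisen closure of the α′-enolate onto a malonate ester. This should give the cyclohexane-1,3-dione ester A3, whose C1 and C6 stereocentres (trans, racemic) disappear on aromatisation.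
- In favour: this annulation is a long-established route to 6-substituted resorcylates, the connectivity of A1 fixes the prenyl group at C3, and the reagents are cheap. In certainty of the ring-forming event it is better than the chosen plan.
- Against: A3 is at the wrong oxidation level. Dehydrogenation to the resorcylate A4 needs halogen, quinone or metal-salt oxidants next to a nucleophilic trisubstituted alkene, which such reagents tend to attack or cyclise onto the neighbouring enol oxygen. A1 needs a regiocontrolled enone synthesis on the methyl side of an unsymmetrical ketone (three to four steps). The acetal on the remote phenol would have to be removed by acid at the very end, beside chromene and prenyl.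
- Comparison: the chosen plan closes ring A directly at the aromatic oxidation level with no oxidant, but its central step is unproven; Alternative 1 moves the uncertainty to the aromatisation. Step counts are about equal.

Alternative 2: The cut is in the pyran ring, at C4′–C3′ and O1′–C2′, and leads to the salicylaldehyde A5 (ring A with a formyl group on C5) and the alkenylboronic acid A6.
- Forward step: a secondary-amine-promoted borono-Mannich condensation of A5 with A6, then loss of the amine and oxa-6π closure, should give A7, which has the constitution of 18.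
- In favour: the regiochemistry is dictated by the aldehyde, and the C–C bond at the hindered C5 is made at a carbonyl that is already in place. As a way of closing the pyran ring it is at least the equal of step 8 in regiocontrol and may be better in driving force.
- Against: it does nothing for ring A, which must still be assembled with all six substituents. A5 requires an extra formylation of 15 at C5 under electrophilic, usually acidic conditions with the prenyl group present. A6 costs more than the enal.
- Comparison: it adds one step and is not a competitor to the ring edit. It is a possible replacement for step 8.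

Alternative 3: The cut removes the C6–CH2 bond and the C1–CO2Me bond from a preformed chromene and leads to the chloroarene A8, the Grignard reagent A9 and methyl chloroformate A10.
- Forward step: a hindered lithium amide metalates C1 between chlorine and the acetal oxygen, and loss of LiCl gives the C1–C6 aryne. A9 adds at C6, distal to the alkoxy group, and the C1 arylmagnesium is acylated by A10 to give A11.
- In favour: two bonds form in one flask, the alkoxy group controls the direction of addition to the aryne, and the reaction class is precedented, so on precedent it is better than the chosen key step. Only a deprotection follows, against three steps in the chosen plan.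
- Against: A8 already carries chromene, prenyl, chlorine and a differentiated oxygen in fixed order, so the regiochemical problem of ring A is moved to a pentasubstituted benzene that needs several controlled steps. The amide base may remove the doubly activated prenyl CH2 or add to the aryne. C6 is hindered by the peri vinyl CH of the pyran, and the flanked arylmagnesium may acylate slowly or twice. Two acetals must be removed by acid beside prenyl and chromene.
- Comparison: it is more convergent but longer before its key step and relies on cryogenic organometallic steps. The chosen plan is shorter to its precursor but rests on an unproven step.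

Key step: step 6

Remark on the chemistry: the target is achiral; the only stereodescriptors in the route are the double-bond geometries of the transient species 12 and 17.

## Steps

Step 1
Reactants: 1 4-hydroxybenzyl alcohol
Product: 2 [4-(tert-butyldimethylsilyloxy)phenyl]methanol
Conditions: TBSCl (1.0 equiv), imidazole (1.2 equiv), DMF, 0 °C
Reagents that add atoms: tert-butyldimethylsilyl chloride, CC(C)(C)[Si](C)(C)Cl
Why: Imidazole-promoted silylation; the phenol is far more acidic than the benzylic alcohol and reacts through its hydrogen-bonded or phenoxide form, so one equivalent of silyl chloride at 0 °C should cap the phenol and leave the CH2OH group for step 2.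

Step 2
Reactants: 2 [4-(tert-butyldimethylsilyloxy)phenyl]methanol
Product: 3 4-(tert-butyldimethylsilyloxy)benzyl bromide
Conditions: CBr4, PPh3, CH2Cl2, 0 °C
Reagents that add atoms: tetrabromomethane, BrC(Br)(Br)Br
Why: Appel reaction; bromide displaces the alkoxyphosphonium ion at the benzylic carbon under neutral conditions that spare the aryl silyl ether. The electron-rich bromide should be used without storage.

Step 3
Reactants: 4 4-hydroxy-6-methyl-2H-pyran-2-one; 3 4-(tert-butyldimethylsilyloxy)benzyl bromide
Product: 6 4-hydroxy-6-{2-[4-(tert-butyldimethylsilyloxy)phenyl]ethyl}-2H-pyran-2-one, via pyranone dianion dilithium salt 5 (not isolated)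
Conditions: LiN(iPr)2 (2.7 equiv), 4 (1.3 equiv), THF–DMPU, –78 → –40 °C; 3 (1.0 equiv), –78 → 0 °C; aq HCl
Reagents that add atoms: none
Why: Dianion alkylation; two equivalents of base remove the O4 hydrogen and then one hydrogen of the C6 methyl group, and the dianion reacts with a benzylic bromide at the last-formed, most basic carbanion centre, a documented reaction of this lactone. The lactone is used in excess so that the labile bromide is the limiting partner.

Step 4
Reactants: 6 4-hydroxy-6-{2-[4-(tert-butyldimethylsilyloxy)phenyl]ethyl}-2H-pyran-2-one; 7 3-methylbut-2-enyl acetate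
Product: 8 4-hydroxy-3-(3-methylbut-2-enyl)-6-{2-[4-(tert-butyldimethylsilyloxy)phenyl]ethyl}-2H-pyran-2-one
Conditions: Pd(PPh3)4 (5 mol %), DBU (1.1 equiv), toluene, 60 °C
Reagents that add atoms: none
Why: Tsuji–Trost allylation with zerovalent palladium; the soft pyranone-4-olate attacks the unsubstituted terminus of the 1,1-dimethylallyl palladium cation and so places a linear prenyl group on C3, the known site of palladium-catalysed allylation of 4-hydroxy-2-pyranones. Any O-allylated material is an allylic ester equivalent and should be re-ionised by the catalyst, which funnels the mixture to the C-alkylated lactone.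

Step 5
Reactants: 8 4-hydroxy-3-(3-methylbut-2-enyl)-6-{2-[4-(tert-butyldimethylsilyloxy)phenyl]ethyl}-2H-pyran-2-one
Product: 9 4-(methoxymethoxy)-3-(3-methylbut-2-enyl)-6-{2-[4-(tert-butyldimethylsilyloxy)phenyl]ethyl}-2H-pyran-2-one
Conditions: MOMCl, iPr2NEt, CH2Cl2, 0 → 25 °C
Reagents that add atoms: chloromethyl methyl ether, COCCl
Why: O-alkylation of a vinylogous acid with a hard, oxocarbenium-like electrophile goes to O4 and fixes the 2-pyranone tautomer. The acetal masks the acidic hydroxyl, whose anion would otherwise consume the enolate and deactivate the lactone carbonyl in step 6.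

Step 6
Reactants: 9 4-(methoxymethoxy)-3-(3-methylbut-2-enyl)-6-{2-[4-(tert-butyldimethylsilyloxy)phenyl]ethyl}-2H-pyran-2-one; 10 methyl acetate
Product: 14 methyl 2-hydroxy-4-(methoxymethoxy)-3-(3-methylbut-2-enyl)-6-{2-[4-(tert-butyldimethylsilyloxy)phenyl]ethyl}benzoate, via lithium enolate of methyl acetate 11 (not isolated), via open-chain diketo ester 12 (not isolated), via cyclic aldol adduct 13 (not isolated)
Conditions: LiN(iPr)2 (4 equiv), 10 (4 equiv), THF, –78 °C; add 9, –78 → –30 °C; AcOH (4 equiv), to 25 °C; DBU (0.3 equiv), 25 °C
Reagents that add atoms: none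
Why: Proposed new method: the hard lithium enolate 11 should add 1,2 to the lactone carbonyl C2 of 9 in a Claisen-type acyl substitution, and collapse of the adduct should expel O1 as the C6 enolate, a vinylogous β-diketonate stabilised through C5, C4 and C3 by the new C2 ketone, so that ring opening is downhill; a second equivalent of 11 then removes a hydrogen from the new C1 methylene, which is why an excess is used. Neutralisation with AcOH should give 12, a 3,7-dioxo ester whose 5-carbonyl is masked as the enol acetal and whose tetrasubstituted double bond (C3=C4 in ring A numbering) keeps C2 and C5 cis as in the lactone. With catalytic DBU the C1 carbon, flanked by the ester and the C2 ketone, should attack the C6 ketone in a 6-exo-trig aldol closure (6-(enolendo)-exo-trig through the C1=C2 enolate, equally allowed as 6-(enolexo) through the ester enolate) to give 13, and E1cB loss of water followed by enolisation of the C2 ketone should aromatise ring A to 14. The net change is exchange of the ring oxygen for the ester-bearing carbon: the lactone carbonyl oxygen becomes the chelated C2 hydroxyl and O1 leaves as water. The closest known reaction types are carbanion-induced ring transformations of 2-pyranones into benzenes, the pyrylium-to-benzene exchange with CH-acids and the base-mediated recyclisation of pyranone-derived polyketo esters to resorcylates; none of them adds an acetate enolate to the carbonyl of a 4-alkoxy-2-pyranone and recloses through C6. No stereocentre is set, since the two centres of 13 are destroyed on aromatisation. The selectivity needed is attack at C2 in preference to conjugate addition at C6, displacement at C4 or proton abstraction from the CH2 on C6; the lithium counter-ion at –78 °C, the alkyl group and two oxygen donors that deactivate C6, the fully substituted C3, and the fact that side-chain deprotonation is a reversible detour while ring opening is not should secure it. The enol acetal keeps C4 from acting as a carbonyl, so lactonisation through O4 or a Claisen-type closure cannot compete with the C1–C6 aldol.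

Step 7
Reactants: 14 methyl 2-hydroxy-4-(methoxymethoxy)-3-(3-methylbut-2-enyl)-6-{2-[4-(tert-butyldimethylsilyloxy)phenyl]ethyl}benzoate
Product: 15 methyl 2,4-dihydroxy-3-(3-methylbut-2-enyl)-6-{2-[4-(tert-butyldimethylsilyloxy)phenyl]ethyl}benzoate
Conditions: HCl (cat.), MeOH–THF, 0 → 25 °C
Reagents that add atoms: none
Why: Acid-catalysed acetal exchange with methanol releases the C4 phenol and dimethoxymethane. Dilute acid at or below room temperature is chosen because aryl silyl ethers are the acid-resistant class of silyl ethers and because stronger acid would cyclise the prenyl group onto a flanking phenol; the chelated C2 hydroxyl and the methyl ester are inert in methanol.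

Step 8
Reactants: 15 methyl 2,4-dihydroxy-3-(3-methylbut-2-enyl)-6-{2-[4-(tert-butyldimethylsilyloxy)phenyl]ethyl}benzoate; 16 3-methylbut-2-enal
Product: 18 methyl 5-{2-[4-(tert-butyldimethylsilyloxy)phenyl]ethyl}-7-hydroxy-2,2-dimethyl-8-(3-methylbut-2-enyl)-2H-chromene-6-carboxylate, via ortho-quinone methide 17 (not isolated)
Conditions: ethylenediammonium diacetate (20 mol %), 16 (3 equiv), toluene, 110 °C
Reagents that add atoms: none
Why: Amine-salt-catalysed chromene annulation (Knoevenagel-type condensation, then oxa-6π electrocyclisation): the enal, activated as its iminium ion, is attacked by C5, loss of the amine gives 17, and ring closure through O4 forms the 2,2-dimethyl-2H-pyran. C5 is the only unsubstituted ring position and is ortho to the C4 hydroxyl and para to the C2 hydroxyl; both ortho positions of the C2 hydroxyl are blocked, so only one regioisomer can form.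

Step 9
Reactants: 18 methyl 5-{2-[4-(tert-butyldimethylsilyloxy)phenyl]ethyl}-7-hydroxy-2,2-dimethyl-8-(3-methylbut-2-enyl)-2H-chromene-6-carboxylate
Product: 19 methyl 7-hydroxy-5-[2-(4-hydroxyphenyl)ethyl]-2,2-dimethyl-8-(3-methylbut-2-enyl)-2H-chromene-6-carboxylate
Conditions: Bu4NF (1.1 equiv), AcOH (1.1 equiv), THF, 0 °C
Reagents that add atoms: none
Why: Fluoride-induced cleavage of the aryl silyl ether, driven by Si–F bond formation. Buffering with AcOH keeps the medium near neutral so that the salicylate ester, the prenyl group and the chromene should be untouched.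

## Compound list

1 | 4-hydroxybenzyl alcohol | OCc1ccc(O)cc1 | starting material
2 | [4-(tert-butyldimethylsilyloxy)phenyl]methanol | OCc1ccc(O[Si](C)(C)C(C)(C)C)cc1 | intermediate
3 | 4-(tert-butyldimethylsilyloxy)benzyl bromide | BrCc1ccc(O[Si](C)(C)C(C)(C)C)cc1 | intermediate
4 | 4-hydroxy-6-methyl-2H-pyran-2-one | CC1=CC(O)=CC(=O)O1 | starting material
5 | dilithium salt of the O4,C7-dianion of 4-hydroxy-6-methyl-2H-pyran-2-one (not isolated) | [Li+].[Li+].[CH2-]C1=CC([O-])=CC(=O)O1 | intermediate
6 | 4-hydroxy-6-{2-[4-(tert-butyldimethylsilyloxy)phenyl]ethyl}-2H-pyran-2-one | O=C1C=C(O)C=C(CCc2ccc(O[Si](C)(C)C(C)(C)C)cc2)O1 | intermediate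
7 | 3-methylbut-2-enyl acetate (prenyl acetate) | CC(=O)OCC=C(C)C | starting material
8 | 4-hydroxy-3-(3-methylbut-2-enyl)-6-{2-[4-(tert-butyldimethylsilyloxy)phenyl]ethyl}-2H-pyran-2-one | O=C1OC(CCc2ccc(O[Si](C)(C)C(C)(C)C)cc2)=CC(O)=C1CC=C(C)C | intermediate
9 | 4-(methoxymethoxy)-3-(3-methylbut-2-enyl)-6-{2-[4-(tert-butyldimethylsilyloxy)phenyl]ethyl}-2H-pyran-2-one | COCOC1=C(CC=C(C)C)C(=O)OC(CCc2ccc(O[Si](C)(C)C(C)(C)C)cc2)=C1 | intermediate
10 | methyl acetate | COC(C)=O | starting material
11 | lithium enolate of methyl acetate, lithium 1-methoxyethenolate (not isolated) | [Li+].[O-]C(=C)OC | intermediate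
12 | methyl (4E)-9-[4-(tert-butyldimethylsilyloxy)phenyl]-5-(methoxymethoxy)-4-(3-methylbut-2-enyl)-3,7-dioxonon-4-enoate (not isolated; neutral form, present as lithium enolates before the quench) | COC(=O)CC(=O)/C(CC=C(C)C)=C(OCOC)\CC(=O)CCc1ccc(O[Si](C)(C)C(C)(C)C)cc1 | intermediate
13 | methyl 6-{2-[4-(tert-butyldimethylsilyloxy)phenyl]ethyl}-6-hydroxy-4-(methoxymethoxy)-3-(3-methylbut-2-enyl)-2-oxocyclohex-3-ene-1-carboxylate (not isolated; racemic mixture of diastereomers, both centres lost on dehydration) | COC(=O)C1C(=O)C(CC=C(C)C)=C(OCOC)CC1(O)CCc1ccc(O[Si](C)(C)C(C)(C)C)cc1 | intermediate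
14 | methyl 2-hydroxy-4-(methoxymethoxy)-3-(3-methylbut-2-enyl)-6-{2-[4-(tert-butyldimethylsilyloxy)phenyl]ethyl}benzoate | COC(=O)c1c(O)c(CC=C(C)C)c(OCOC)cc1CCc1ccc(O[Si](C)(C)C(C)(C)C)cc1 | intermediate
15 | methyl 2,4-dihydroxy-3-(3-methylbut-2-enyl)-6-{2-[4-(tert-butyldimethylsilyloxy)phenyl]ethyl}benzoate | COC(=O)c1c(O)c(CC=C(C)C)c(O)cc1CCc1ccc(O[Si](C)(C)C(C)(C)C)cc1 | intermediate
16 | 3-methylbut-2-enal | CC(C)=CC=O | starting material
17 | methyl (5Z)-2-hydroxy-5-(3-methylbut-2-enylidene)-3-(3-methylbut-2-enyl)-4-oxo-6-{2-[4-(tert-butyldimethylsilyloxy)phenyl]ethyl}cyclohexa-2,6-diene-1-carboxylate (ortho-quinone methide, not isolated; drawn in the geometry that cyclises) | CC(C)=C/C=C1\C(=O)C(CC=C(C)C)=C(O)C(C(=O)OC)=C1CCc1ccc(O[Si](C)(C)C(C)(C)C)cc1 | intermediate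
18 | methyl 5-{2-[4-(tert-butyldimethylsilyloxy)phenyl]ethyl}-7-hydroxy-2,2-dimethyl-8-(3-methylbut-2-enyl)-2H-chromene-6-carboxylate | COC(=O)c1c(O)c(CC=C(C)C)c2OC(C)(C)C=Cc2c1CCc1ccc(O[Si](C)(C)C(C)(C)C)cc1 | intermediate
19 | methyl 7-hydroxy-5-[2-(4-hydroxyphenyl)ethyl]-2,2-dimethyl-8-(3-methylbut-2-enyl)-2H-chromene-6-carboxylate | COC(=O)c1c(O)c(CC=C(C)C)c2c(c1CCc1ccc(O)cc1)C=CC(C)(C)O2 | target

## Step count and least certain steps

Total step count: 9. Longest linear sequence: 9 steps (1 to 19); the lactone 4 enters at step 3, the acetate 7 at step 4, the ester 10 at step 6 and the enal 16 at step 8.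

Step 6 (key step, proposed new method). The most likely failure is proton transfer from the CH2 on C6 of 9 to the enolate 11, because 9 is a vinylogous ester with acidic γ-hydrogens and its lactone carbonyl is deactivated by the C4 oxygen. Carbonyl addition may then be outrun, or conjugate addition at C6 may take over; a second possibility is incomplete aldol closure of 12.

The fallback uses known chemistry only, sets out from 3 and comes back at 15, bypassing steps 3 to 7. Commercial methyl 2,4-dihydroxy-6-methylbenzoate is C-alkylated through its sodium phenoxide in toluene (NaH, prenyl bromide); ortho-C-alkylation of the tight ion pair favours the carbon between the two oxygens and should give methyl 2,4-dihydroxy-6-methyl-3-(3-methylbut-2-enyl)benzoate F1. Both phenols are capped (MOMCl, NaH, DMF) to give methyl 2,4-bis(methoxymethoxy)-6-methyl-3-(3-methylbut-2-enyl)benzoate F2. Lateral lithiation of the C6 methyl group with LiN(iPr)2 at –78 °C (ester-stabilised ortho-toluate anion) and alkylation with 3 should give methyl 2,4-bis(methoxymethoxy)-3-(3-methylbut-2-enyl)-6-{2-[4-(tert-butyldimethylsilyloxy)phenyl]ethyl}benzoate F3. Dilute HCl in methanol then removes both acetals and returns 15.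

Step 4. The likely failures are allylation on oxygen that is not corrected by re-ionisation, attack at the tertiary end of the allyl–palladium intermediate, and a second allylation at C3, all of which follow from the ambident and still acidic nature of the lactone.

The fallback places the prenyl group before the ring is made; it sets out from 3 and comes back at 8. Methyl acetoacetate is alkylated with prenyl bromide (K2CO3, acetone) to methyl 2-acetyl-5-methylhex-4-enoate F4. Double deprotonation (NaH, then n-BuLi, THF, 0 °C) and acylation at the terminal carbon with N-methoxy-N-methylacetamide should give methyl 2-(3-methylbut-2-enyl)-3,5-dioxohexanoate F5. Heating with DBU in toluene lactonises it, with loss of methanol, to 4-hydroxy-6-methyl-3-(3-methylbut-2-enyl)-2H-pyran-2-one F6. Double deprotonation of F6 with LiN(iPr)2 and alkylation with 3, as in step 3, returns 8.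

Step 8. The likely failure is slow C–C bond formation at C5, which is flanked by the arylethyl chain and sits on a ring deactivated by the ester, so that self-condensation of the enal consumes the reagent first.

The fallback builds the pyran by a sigmatropic route; it sets out from 15 and comes back at 18. The unchelated C4 hydroxyl is alkylated with 3-chloro-3-methylbut-1-yne (K2CO3, KI, CuI cat., acetone, reflux) to methyl 2-hydroxy-4-(2-methylbut-3-yn-2-yloxy)-3-(3-methylbut-2-enyl)-6-{2-[4-(tert-butyldimethylsilyloxy)phenyl]ethyl}benzoate F7. Heating in xylene at 140 °C should bring about aryl propargyl ether Claisen rearrangement to C5 (the only free ortho position), enolisation, [1,5]-hydrogen shift and oxa-6π closure to give 18.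

Step 7. The likely failure is acid-induced cyclisation of the prenyl group onto one of the flanking phenols, or partial loss of the silyl ether, if the acetal resists the mild acid.

The fallback replaces the acetal by a group removed without acid; it sets out from 8 and comes back at 15. Mitsunobu etherification of 8 with prop-2-en-1-ol (PPh3, diisopropyl azodicarboxylate, THF) should give 4-(prop-2-enyloxy)-3-(3-methylbut-2-enyl)-6-{2-[4-(tert-butyldimethylsilyloxy)phenyl]ethyl}-2H-pyran-2-one F8. The ring edit of step 6 with 11 is then run on F8. It should pass through methyl (4E)-9-[4-(tert-butyldimethylsilyloxy)phenyl]-4-(3-methylbut-2-enyl)-3,7-dioxo-5-(prop-2-enyloxy)non-4-enoate F9 and methyl 6-{2-[4-(tert-butyldimethylsilyloxy)phenyl]ethyl}-6-hydroxy-3-(3-methylbut-2-enyl)-2-oxo-4-(prop-2-enyloxy)cyclohex-3-ene-1-carboxylate F10, and give methyl 2-hydroxy-3-(3-methylbut-2-enyl)-4-(prop-2-enyloxy)-6-{2-[4-(tert-butyldimethylsilyloxy)phenyl]ethyl}benzoate F11. Allyl transfer to morpholine with Pd(PPh3)4 (zerovalent palladium, THF, 25 °C) then returns 15 under neutral conditions.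

## Further compounds

F1 | step 6 | methyl 2,4-dihydroxy-6-methyl-3-(3-methylbut-2-enyl)benzoate | COC(=O)c1c(C)cc(O)c(CC=C(C)C)c1O
F2 | step 6 | methyl 2,4-bis(methoxymethoxy)-6-methyl-3-(3-methylbut-2-enyl)benzoate | COCOc1cc(C)c(C(=O)OC)c(OCOC)c1CC=C(C)C
F3 | step 6 | methyl 2,4-bis(methoxymethoxy)-3-(3-methylbut-2-enyl)-6-{2-[4-(tert-butyldimethylsilyloxy)phenyl]ethyl}benzoate | COCOc1cc(CCc2ccc(O[Si](C)(C)C(C)(C)C)cc2)c(C(=O)OC)c(OCOC)c1CC=C(C)C
F4 | step 4 | methyl 2-acetyl-5-methylhex-4-enoate (racemic) | COC(=O)C(CC=C(C)C)C(C)=O
F5 | step 4 | methyl 2-(3-methylbut-2-enyl)-3,5-dioxohexanoate (racemic) | COC(=O)C(CC=C(C)C)C(=O)CC(C)=O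
F6 | step 4 | 4-hydroxy-6-methyl-3-(3-methylbut-2-enyl)-2H-pyran-2-one | CC1=CC(O)=C(CC=C(C)C)C(=O)O1
F7 | step 8 | methyl 2-hydroxy-4-(2-methylbut-3-yn-2-yloxy)-3-(3-methylbut-2-enyl)-6-{2-[4-(tert-butyldimethylsilyloxy)phenyl]ethyl}benzoate | COC(=O)c1c(O)c(CC=C(C)C)c(OC(C)(C)C#C)cc1CCc1ccc(O[Si](C)(C)C(C)(C)C)cc1
F8 | step 7 | 4-(prop-2-enyloxy)-3-(3-methylbut-2-enyl)-6-{2-[4-(tert-butyldimethylsilyloxy)phenyl]ethyl}-2H-pyran-2-one | C=CCOC1=C(CC=C(C)C)C(=O)OC(CCc2ccc(O[Si](C)(C)C(C)(C)C)cc2)=C1
F9 | step 7 | methyl (4E)-9-[4-(tert-butyldimethylsilyloxy)phenyl]-4-(3-methylbut-2-enyl)-3,7-dioxo-5-(prop-2-enyloxy)non-4-enoate | COC(=O)CC(=O)/C(CC=C(C)C)=C(OCC=C)\CC(=O)CCc1ccc(O[Si](C)(C)C(C)(C)C)cc1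
F10 | step 7 | methyl 6-{2-[4-(tert-butyldimethylsilyloxy)phenyl]ethyl}-6-hydroxy-3-(3-methylbut-2-enyl)-2-oxo-4-(prop-2-enyloxy)cyclohex-3-ene-1-carboxylate (racemic mixture of diastereomers) | COC(=O)C1C(=O)C(CC=C(C)C)=C(OCC=C)CC1(O)CCc1ccc(O[Si](C)(C)C(C)(C)C)cc1
F11 | step 7 | methyl 2-hydroxy-3-(3-methylbut-2-enyl)-4-(prop-2-enyloxy)-6-{2-[4-(tert-butyldimethylsilyloxy)phenyl]ethyl}benzoate | COC(=O)c1c(O)c(CC=C(C)C)c(OCC=C)cc1CCc1ccc(O[Si](C)(C)C(C)(C)C)cc1
A1 | alternative 1 | (3E)-1-[4-(methoxymethoxy)phenyl]-9-methyldeca-3,8-dien-5-one | COCOc1ccc(CC/C=C/C(=O)CCC=C(C)C)cc1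
A2 | alternative 1 | dimethyl malonate | COC(=O)CC(=O)OC
A3 | alternative 1 | methyl trans-4-hydroxy-6-{2-[4-(methoxymethoxy)phenyl]ethyl}-3-(3-methylbut-2-enyl)-2-oxocyclohex-3-ene-1-carboxylate (racemic, one enantiomer drawn) | COC(=O)[C@H]1[C@H](CCc2ccc(OCOC)cc2)CC(O)=C(CC=C(C)C)C1=O
A4 | alternative 1 | methyl 2,4-dihydroxy-6-{2-[4-(methoxymethoxy)phenyl]ethyl}-3-(3-methylbut-2-enyl)benzoate | COC(=O)c1c(O)c(CC=C(C)C)c(O)cc1CCc1ccc(OCOC)cc1
A5 | alternative 2 | methyl 3-formyl-4,6-dihydroxy-5-(3-methylbut-2-enyl)-2-{2-[4-(tert-butyldimethylsilyloxy)phenyl]ethyl}benzoate | COC(=O)c1c(O)c(CC=C(C)C)c(O)c(C=O)c1CCc1ccc(O[Si](C)(C)C(C)(C)C)cc1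
A6 | alternative 2 | (2-methylprop-1-enyl)boronic acid | CC(C)=CB(O)O
A7 | alternative 2 | methyl 5-{2-[4-(tert-butyldimethylsilyloxy)phenyl]ethyl}-7-hydroxy-2,2-dimethyl-8-(3-methylbut-2-enyl)-2H-chromene-6-carboxylate | COC(=O)c1c(O)c(CC=C(C)C)c2OC(C)(C)C=Cc2c1CCc1ccc(O[Si](C)(C)C(C)(C)C)cc1
A8 | alternative 3 | 5-chloro-7-(methoxymethoxy)-2,2-dimethyl-8-(3-methylbut-2-enyl)-2H-chromene | COCOc1cc(Cl)c2C=CC(C)(C)Oc2c1CC=C(C)C
A9 | alternative 3 | {2-[4-(methoxymethoxy)phenyl]ethyl}magnesium bromide | COCOc1ccc(CC[Mg]Br)cc1
A10 | alternative 3 | methyl chloroformate | COC(=O)Cl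
A11 | alternative 3 | methyl 7-(methoxymethoxy)-5-{2-[4-(methoxymethoxy)phenyl]ethyl}-2,2-dimethyl-8-(3-methylbut-2-enyl)-2H-chromene-6-carboxylate | COCOc1c(C(=O)OC)c(CCc2ccc(OCOC)cc2)c2C=CC(C)(C)Oc2c1CC=C(C)C
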